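## Retrosynthetic overview

1. Structural feature: the dihydrofuran ring O1–C2–C3–C3a–C7a carries the veratryl group on C2 and a single exocyclic carbon (CH2OH) on C3, next to aryl carbon C3a. This is the pyranone ring O1–C2–C3–C4–C4a–C8a of a flavanone with C4 squeezed out, so the CH2OH carbon is the former carbonyl carbon.
2. Late disconnections: the acid comes from its methyl ester by saponification, and the ester from a C5 bromide plus methyl acrylate by Heck coupling. The CH2OH and the 7-OH come from a methyl ester and an aryl pivalate in one hydride step.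
3. Key disconnection: the trans-2,3-dihydrobenzofuran-3-carboxylate comes from an (R)-flavanone by an iodine(III)-induced 1,2-shift of C4a from C4 to C3.
4. The flavanone comes from 6-bromo-8-pivaloyloxychromone and 3,4-dimethoxyphenylboronic acid by Pd(II)/PyOx asymmetric conjugate addition, which sets C2. The chromone comes from a brominated o-hydroxyacetophenone and DMF dimethyl acetal.
5. Ring order: both benzene rings are bought, the pyranone is closed first, the veratryl ring is attached to it, the pyranone is contracted to the dihydrofuran, and the side chain is added last.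

Key step: step 7

Assumption: (S)-t-BuPyOx is taken to deliver the aryl group to the same enone face of a chromone as of a 3-substituted cyclohexenone, which corresponds to 2R. The sign is to be confirmed on the flavanone by CD or rotation, and the equally available (R)-ligand would be used if the sense proved opposite.

## Route

Step 1
Reactants: 1 1-(2-hydroxy-3-methoxyphenyl)ethanone
Product: 2 1-(5-bromo-2-hydroxy-3-methoxyphenyl)ethanone
Conditions: NBS (1.05 equiv), MeCN, 0 °C → rt
Reagents that add atoms: N-bromosuccinimide, O=C1CCC(=O)N1Br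
Why: Electrophilic aromatic bromination: the phenol OH directs to C5, its only free ortho/para position (also meta to the acetyl group), and NBS in a polar solvent without initiator or added acid should favour ring over α-keto bromination.

Step 2
Reactants: 2 1-(5-bromo-2-hydroxy-3-methoxyphenyl)ethanone; 3 N,N-dimethylformamide dimethyl acetal
Product: 4 (E)-1-(5-bromo-2-hydroxy-3-methoxyphenyl)-3-(dimethylamino)prop-2-en-1-one
Conditions: 3 (2 equiv), toluene, 100 °C
Reagents that add atoms: N,N-dimethylformamide dimethyl acetal (3), COC(OC)N(C)C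
Why: Amide-acetal condensation (enaminone formation): the methyl ketone is the only acidic C–H site, methanol is driven off at 100 °C, and the hydrogen-bonded ortho-phenol should stay unmethylated.

Step 3
Reactants: 4 (E)-1-(5-bromo-2-hydroxy-3-methoxyphenyl)-3-(dimethylamino)prop-2-en-1-one
Product: 5 6-bromo-8-methoxychromen-4-one
Conditions: conc. HCl, CH2Cl2, 40 °C
Reagents that add atoms: none
Why: Standard enaminone route to chromones: once the vinylogous amide is protonated the ortho-phenol adds to the β-carbon and dimethylamine is eliminated (addition–elimination), which closes the pyranone ring.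

Step 4
Reactants: 5 6-bromo-8-methoxychromen-4-one
Product: 6 6-bromo-8-hydroxychromen-4-one
Conditions: BBr3 (3 equiv), CH2Cl2, −78 °C → rt; then ice/H2O
Reagents that add atoms: none
Why: Lewis-acid aryl methyl ether cleavage with BBr3, placed here because 5 holds a single methoxy group, so no selectivity against the later veratryl methoxy groups is needed and the chromone carbonyl only ties up one equivalent of reagent.

Step 5
Reactants: 6 6-bromo-8-hydroxychromen-4-one
Product: 7 6-bromo-4-oxochromen-8-yl pivalate
Conditions: PivCl (1.2 equiv), Et3N (1.5 equiv), DMAP (5 mol %), CH2Cl2, 0 °C → rt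
Reagents that add atoms: pivaloyl chloride, CC(C)(C)C(=O)Cl
Why: DMAP-catalysed O-acylation: the hindered, electron-withdrawing pivalate keeps the phenol away from palladium and iodine(III), should survive water at 60 °C and catalytic acid, and needs no separate removal because step 8 cleaves it.

Step 6
Reactants: 7 6-bromo-4-oxochromen-8-yl pivalate; 8 3,4-dimethoxyphenylboronic acid
Product: 9 (R)-6-bromo-2-(3,4-dimethoxyphenyl)-4-oxochroman-8-yl pivalate
Conditions: Pd(OCOCF3)2 (5 mol %), (S)-t-BuPyOx (6 mol %), NH4PF6 (30 mol %), H2O (5 equiv), 8 (2 equiv), ClCH2CH2Cl, 60 °C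
Reagents that add atoms: 3,4-dimethoxyphenylboronic acid (8), COc1ccc(B(O)O)cc1OC
Why: Pd(II)/pyridine-oxazoline-catalysed asymmetric conjugate addition of an arylboronic acid to a chromone (transmetallation, enantiodetermining carbopalladation of C2=C3, protonolysis of the Pd enolate): the tert-butyl group of the ligand selects the enone face and sets C2 as R, and because the cycle stays at Pd(II) the aryl bromide should not be touched.

Step 7
Reactants: 9 (R)-6-bromo-2-(3,4-dimethoxyphenyl)-4-oxochroman-8-yl pivalate
Product: 13 methyl (2R,3R)-5-bromo-2-(3,4-dimethoxyphenyl)-7-(pivaloyloxy)-2,3-dihydrobenzofuran-3-carboxylate (2,3-trans), via enol ether 10 (not isolated), via iodanyl ketal 11 (not isolated), via dimethoxycarbenium ion 12 (not isolated)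
Conditions: PhI(OAc)2 (1.2 equiv), conc. H2SO4 (cat.), HC(OMe)3, 0 °C → rt
Reagents that add atoms: trimethyl orthoformate, COC(OC)OC
Why: Acidic orthoformate converts the C4 ketone into enol ether 10, the iodine(III) electrophile adds to C3 on the face away from the C2 aryl group while methanol caps C4 to give iodanyl ketal 11, aryl carbon C4a then moves from C4 to C3 through a phenonium-type bridge as iodobenzene departs, and cation 12 loses a methyl group to acetate to leave the methyl ester. The closest known reaction type is this very one, the hypervalent-iodine (or thallium(III)) oxidative ring contraction of flavanones in trimethyl orthoformate to methyl trans-2-aryl-2,3-dihydrobenzofuran-3-carboxylates, itself the cyclic form of the aryl ketone to arylacetate 1,2-aryl shift. The five-membered ring O1–C2–C3–C3a–C7a is closed by ring contraction, the C3–C4a bond forming as the C4–C4a bond breaks, with no new C–O bond and with C4 expelled as the exocyclic ester carbon. C3 is controlled by the resident C2 centre: iodination trans to the veratryl group followed by backside entry of C4a (inversion) places CO2Me trans to the aryl group (2R,3R), which is also the more stable arrangement at this epimerisable position, and no bond to C2 is made or broken. The selectivity needed is C4a shift over veratryl 2→3 shift (isoflavone path) and over simple elimination (flavone path); in the diequatorial half-chair of 11 the C3–I bond is antiperiplanar to C4–C4a, whereas the veratryl shift needs the diaxial conformer, which suffers a 1,3-diaxial clash between the aryl group and the axial ketal methoxy group, and O1 ortho to C4a together with the two ketal oxygens stabilises the charge that develops in the wanted shift. Bromide and pivalate keep the benzo ring out of reach of the oxidant, and catalytic acid, low temperature and short contact time should limit reversible C2–O1 ionisation (loss of ee), attack of iodine(III) on the veratryl ring and methanolysis of the pivalate.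

Step 8
Reactants: 13 methyl (2R,3R)-5-bromo-2-(3,4-dimethoxyphenyl)-7-(pivaloyloxy)-2,3-dihydrobenzofuran-3-carboxylate
Product: 14 (2R,3S)-5-bromo-2-(3,4-dimethoxyphenyl)-3-(hydroxymethyl)-2,3-dihydrobenzofuran-7-ol
Conditions: LiAlH4 (2.5 equiv), THF, −20 → 0 °C; then aq. Rochelle salt
Reagents that add atoms: none
Why: Hydride reduction with LiAlH4: the methyl ester goes to the primary alcohol and the aryl pivalate is cleaved reductively in the same flask, the aryl bromide is inert at or below 0 °C, fast carbonyl addition at low temperature should outrun enolisation at C3 (no epimerisation, no β-elimination of O1), and the C3 descriptor changes from R to S only through CIP priorities.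

Step 9
Reactants: 14 (2R,3S)-5-bromo-2-(3,4-dimethoxyphenyl)-3-(hydroxymethyl)-2,3-dihydrobenzofuran-7-ol; 15 methyl acrylate
Product: 16 methyl (E)-3-[(2R,3S)-2-(3,4-dimethoxyphenyl)-7-hydroxy-3-(hydroxymethyl)-2,3-dihydrobenzofuran-5-yl]acrylate
Conditions: Pd(OAc)2 (5 mol %), P(o-tol)3 (12 mol %), Et3N (3 equiv), 15 (3 equiv), DMF (degassed), 90 °C
Reagents that add atoms: methyl acrylate (15), C=CC(=O)OC
Why: Mizoroki–Heck reaction: oxidative addition into the C5–Br bond, syn insertion of the acrylate and syn β-hydride elimination give the E-cinnamate, free phenols and primary alcohols are tolerated with an amine base, and neither stereocentre takes part.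

Step 10
Reactants: 16 methyl (E)-3-[(2R,3S)-2-(3,4-dimethoxyphenyl)-7-hydroxy-3-(hydroxymethyl)-2,3-dihydrobenzofuran-5-yl]acrylate
Product: 17 (E)-3-[(2R,3S)-2-(3,4-dimethoxyphenyl)-7-hydroxy-3-(hydroxymethyl)-2,3-dihydrobenzofuran-5-yl]acrylic acid (CNP0193199.1)
Conditions: LiOH·H2O (5 equiv), THF/MeOH/H2O (degassed, Ar), rt; then 1 M HCl, 0 °C, to pH 3
Reagents that add atoms: lithium hydroxide, [Li+].[OH-]
Why: Ester saponification (BAc2): only the methyl ester reacts, C2 and C3 carry no acidic hydrogen, the methylated 4'-oxygen blocks quinone-methide opening of the C2–O1 bond, and exclusion of oxygen protects the phenoxide until the cold acidification.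

## Compound list

1 | 1-(2-hydroxy-3-methoxyphenyl)ethanone | CC(=O)c1cccc(OC)c1O | starting material
2 | 1-(5-bromo-2-hydroxy-3-methoxyphenyl)ethanone | CC(=O)c1cc(Br)cc(OC)c1O | intermediate
3 | N,N-dimethylformamide dimethyl acetal | COC(OC)N(C)C | starting material
4 | (E)-1-(5-bromo-2-hydroxy-3-methoxyphenyl)-3-(dimethylamino)prop-2-en-1-one | CN(C)/C=C/C(=O)c1cc(Br)cc(OC)c1O | intermediate
5 | 6-bromo-8-methoxychromen-4-one | COc1cc(Br)cc2c(=O)ccoc12 | intermediate
6 | 6-bromo-8-hydroxychromen-4-one | Oc1cc(Br)cc2c(=O)ccoc12 | intermediate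
7 | 6-bromo-4-oxochromen-8-yl pivalate | CC(C)(C)C(=O)Oc1cc(Br)cc2c(=O)ccoc12 | intermediate
8 | 3,4-dimethoxyphenylboronic acid | COc1ccc(B(O)O)cc1OC | starting material
9 | (R)-6-bromo-2-(3,4-dimethoxyphenyl)-4-oxochroman-8-yl pivalate | COc1ccc([C@H]2CC(=O)c3cc(Br)cc(OC(=O)C(C)(C)C)c3O2)cc1OC | intermediate
10 | (R)-6-bromo-2-(3,4-dimethoxyphenyl)-4-methoxy-2H-chromen-8-yl pivalate (enol ether) | COc1ccc([C@H]2C=C(OC)c3cc(Br)cc(OC(=O)C(C)(C)C)c3O2)cc1OC | intermediate
11 | (2S,3S)-3-[acetoxy(phenyl)-λ3-iodanyl]-6-bromo-2-(3,4-dimethoxyphenyl)-4,4-dimethoxychroman-8-yl pivalate (2,3-trans; C2 spatially unchanged, descriptor altered by CIP priority) | COc1ccc([C@@H]2Oc3c(OC(=O)C(C)(C)C)cc(Br)cc3C(OC)(OC)[C@H]2I(OC(C)=O)c4ccccc4)cc1OC | intermediate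
12 | [(2R,3R)-5-bromo-2-(3,4-dimethoxyphenyl)-7-(pivaloyloxy)-2,3-dihydrobenzofuran-3-yl]dimethoxycarbenium ion | COc1ccc([C@@H]2Oc3c(OC(=O)C(C)(C)C)cc(Br)cc3[C@H]2C(=[O+]C)OC)cc1OC | intermediate
13 | methyl (2R,3R)-5-bromo-2-(3,4-dimethoxyphenyl)-7-(pivaloyloxy)-2,3-dihydrobenzofuran-3-carboxylate (trans) | COc1ccc([C@@H]2Oc3c(OC(=O)C(C)(C)C)cc(Br)cc3[C@H]2C(=O)OC)cc1OC | intermediate
14 | (2R,3S)-5-bromo-2-(3,4-dimethoxyphenyl)-3-(hydroxymethyl)-2,3-dihydrobenzofuran-7-ol | COc1ccc([C@@H]2Oc3c(O)cc(Br)cc3[C@H]2CO)cc1OC | intermediate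
15 | methyl acrylate | C=CC(=O)OC | starting material
16 | methyl (E)-3-[(2R,3S)-2-(3,4-dimethoxyphenyl)-7-hydroxy-3-(hydroxymethyl)-2,3-dihydrobenzofuran-5-yl]acrylate | COc1ccc([C@@H]2Oc3c(O)cc(/C=C/C(=O)OC)cc3[C@H]2CO)cc1OC | intermediate
17 | (E)-3-[(2R,3S)-2-(3,4-dimethoxyphenyl)-7-hydroxy-3-(hydroxymethyl)-2,3-dihydrobenzofuran-5-yl]acrylic acid (CNP0193199.1) | COc1ccc([C@@H]2Oc3c(O)cc(/C=C/C(=O)O)cc3[C@H]2CO)cc1OC | target

## Step count and risks

Total step count: 10. Longest linear sequence: 10 steps (1 → 17).

### Steps most likely to fail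

**Step 7.**
- What may go wrong:
  - The electron-rich veratryl group may migrate from C2 to C3 in place of C4a.
  - Simple elimination may aromatise the pyranone.
  - Iodine(III) may attack the veratryl ring.
  - Reversible acid opening of the C2–O1 bond may erode the ee, which is therefore to be measured on 9 and again on 13.
- Fallback: it sets out from 9 and returns at 13. It replaces the cationic shift by a Wolff ring contraction, in which only the group on the carbonyl carbon (C4a) can migrate.
- Compound 9 is deprotonated with LiHMDS in THF at −78 °C and acylated at once with 2,2,2-trifluoroethyl trifluoroacetate to the 3-trifluoroacetylflavanone F1.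
- Mesyl azide and Et3N in aqueous MeCN (detrifluoroacetylative Regitz diazo transfer) give the 3-diazoflavanone F2.
- Irradiation (365–400 nm LED) in MeOH expels nitrogen from this s-Z-locked diazoketone. C4a shifts in concert to give the ring-contracted ketene F3.
- Methanol adds to F3, and protonation from the face away from the aryl group should give mainly the cis ester F4.
- DBU in CH2Cl2 equilibrates F4 to the trans ester 13.
- The short-lived enolate at −78 °C is the point where ring opening must be watched.

**Step 6.**
- What may go wrong: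
  - Protodeboronation or homocoupling of the electron-rich boronic acid may outrun a slow carbopalladation.
  - The catalyst may precipitate.
  - Facial selectivity may be insufficient.
  - The product may partly racemise by ring opening at 60 °C.
- Fallback: it sets out from 2 and returns at 9. It builds the C2–aryl connection by carbonyl chemistry and obtains the enantiomer by resolution.
- Compound 2 is demethylated with BBr3 to 1-(5-bromo-2,3-dihydroxyphenyl)ethanone F5.
- Claisen–Schmidt condensation with 3,4-dimethoxybenzaldehyde (KOH, EtOH, argon) gives the 2',3'-dihydroxychalcone F6.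
- NaOAc in refluxing EtOH closes F6 by oxa-Michael addition to the racemic 8-hydroxyflavanone F7.
- PivCl in pyridine gives the racemic flavanone pivalate F8.
- Kinetic resolution follows by Noyori-type asymmetric transfer hydrogenation (Cp*Rh–TsDPEN, HCO2H/Et3N, EtOAc). The catalyst antipode is chosen so that the 2S ketone reacts fast.
- The unwanted enantiomer is thereby converted into the cis-(2S,4S)-flavan-4-ol F9, and unreacted 9 is separated from it by chromatography.

**Step 9.**
- What may go wrong:
  - Oxidative addition into a bromide para to O1 may be sluggish, and phenoxide formation makes it worse.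
  - Palladium may precipitate.
  - The phenoxide may be oxidised by air.
  - The phenol may add to the acrylate by oxa-Michael addition.
- Fallback: it sets out from 14 and returns at 16. It forms the side chain by carbonyl olefination, without palladium.
- TBSCl and imidazole in DMF give the bis-TBS ether F10.
- Bromine–lithium exchange (n-BuLi, THF, −78 °C) and a DMF quench give the 5-carbaldehyde F11.
- Horner–Wadsworth–Emmons olefination with trimethyl phosphonoacetate (LiCl, DBU, MeCN) gives the bis-TBS E-cinnamate F12.
- TBAF buffered with AcOH in THF at 0 °C releases 16.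

## Further compounds

F1 | step 7 | (2R)-6-bromo-2-(3,4-dimethoxyphenyl)-4-oxo-3-(trifluoroacetyl)chroman-8-yl pivalate (C3 undefined, largely enolised) | COc1ccc([C@H]2C(C(=O)C(F)(F)F)C(=O)c3cc(Br)cc(OC(=O)C(C)(C)C)c3O2)cc1OC
F2 | step 7 | (2S)-6-bromo-3-diazo-2-(3,4-dimethoxyphenyl)-4-oxochroman-8-yl pivalate (C2 spatially unchanged, descriptor altered by CIP priority) | COc1ccc([C@H]2C(=[N+]=[N-])C(=O)c3cc(Br)cc(OC(=O)C(C)(C)C)c3O2)cc1OC
F3 | step 7 | 5-bromo-2-(3,4-dimethoxyphenyl)-3-(oxomethylidene)-2,3-dihydrobenzofuran-7-yl pivalate (ketene, C2 spatially unchanged) | COc1ccc([C@@H]2Oc3c(OC(=O)C(C)(C)C)cc(Br)cc3C2=C=O)cc1OC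
F4 | step 7 | methyl (2R,3S)-5-bromo-2-(3,4-dimethoxyphenyl)-7-(pivaloyloxy)-2,3-dihydrobenzofuran-3-carboxylate (cis) | COc1ccc([C@@H]2Oc3c(OC(=O)C(C)(C)C)cc(Br)cc3[C@@H]2C(=O)OC)cc1OC
F5 | step 6 | 1-(5-bromo-2,3-dihydroxyphenyl)ethanone | CC(=O)c1cc(Br)cc(O)c1O
F6 | step 6 | (E)-1-(5-bromo-2,3-dihydroxyphenyl)-3-(3,4-dimethoxyphenyl)prop-2-en-1-one | COc1ccc(/C=C/C(=O)c2cc(Br)cc(O)c2O)cc1OC
F7 | step 6 | rac-6-bromo-2-(3,4-dimethoxyphenyl)-8-hydroxychroman-4-one | COc1ccc(C2CC(=O)c3cc(Br)cc(O)c3O2)cc1OC
F8 | step 6 | rac-6-bromo-2-(3,4-dimethoxyphenyl)-4-oxochroman-8-yl pivalate | COc1ccc(C2CC(=O)c3cc(Br)cc(OC(=O)C(C)(C)C)c3O2)cc1OC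
F9 | step 6 | (2S,4S)-6-bromo-2-(3,4-dimethoxyphenyl)-4-hydroxychroman-8-yl pivalate (2,4-cis) | COc1ccc([C@@H]2C[C@H](O)c3cc(Br)cc(OC(=O)C(C)(C)C)c3O2)cc1OC
F10 | step 9 | (2R,3S)-5-bromo-7-(tert-butyldimethylsilyloxy)-3-[(tert-butyldimethylsilyloxy)methyl]-2-(3,4-dimethoxyphenyl)-2,3-dihydrobenzofuran | COc1ccc([C@@H]2Oc3c(O[Si](C)(C)C(C)(C)C)cc(Br)cc3[C@H]2CO[Si](C)(C)C(C)(C)C)cc1OC
F11 | step 9 | (2R,3S)-7-(tert-butyldimethylsilyloxy)-3-[(tert-butyldimethylsilyloxy)methyl]-2-(3,4-dimethoxyphenyl)-2,3-dihydrobenzofuran-5-carbaldehyde | COc1ccc([C@@H]2Oc3c(O[Si](C)(C)C(C)(C)C)cc(C=O)cc3[C@H]2CO[Si](C)(C)C(C)(C)C)cc1OC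
F12 | step 9 | methyl (E)-3-[(2R,3S)-7-(tert-butyldimethylsilyloxy)-3-[(tert-butyldimethylsilyloxy)methyl]-2-(3,4-dimethoxyphenyl)-2,3-dihydrobenzofuran-5-yl]acrylate | COc1ccc([C@@H]2Oc3c(O[Si](C)(C)C(C)(C)C)cc(/C=C/C(=O)OC)cc3[C@H]2CO[Si](C)(C)C(C)(C)C)cc1OC
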